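(Readings and results come from a simulation with made-up constants.)

A closed, stirred vessel at one temperature turns starting material and coupling partner into target on a free catalyst. The charges differ from day to day.

in all of them: free catalyst 0.0160 M

| flask | starting material | coupling partner | time |
|---|---|---|---|
| Saturday's | 0.800 M | 0.960 M |  |
| Thursday's | 0.320 M | 0.480 M |  |
| Tuesday's | 1.20 M | 0.960 M |  |
| Wednesday's | 2.40 M | 0.960 M | 9.4 h |

| run | time / h | [target] / M |
|---|---|---|
| Saturday's run | 0.72 | 0.0615 |
| Saturday's run | 2.2 | 0.1798 |
| Saturday's run | 4.2 | 0.3063 |
| Saturday's run | 6.6 | 0.4099 |
| Saturday's run | 9.4 | 0.4688 |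
| Thursday's run | 0.72 | 0.0337 |
| Thursday's run | 2.2 | 0.0848 |
| Thursday's run | 4.2 | 0.1429 |
| Thursday's run | 6.6 | 0.1824 |
| Thursday's run | 9.4 | 0.2046 |
| Tuesday's run | 0.72 | 0.0685 |
| Tuesday's run | 2.2 | 0.1896 |
| Tuesday's run | 4.2 | 0.3272 |
| Tuesday's run | 6.6 | 0.4507 |
| Tuesday's run | 9.4 | 0.5491 |

(scatter of a reading: 0.002 M)

- Overall: starting material + coupling partner -> target, with free catalyst as catalyst.
- Constant volume, constant temperature.
- Bound and free are read together.
- An order is taken over about fifteen percent of the charge, up and down.

- reaction order in [starting material] at the outset, round the charge of the Saturday's run, defined at two percent of the starting material turned into target (one fixed amount of target, the same in the runs compared)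
- reaction order in [coupling partner] at the outset, round the charge of the Saturday's run, defined at two percent of the starting material turned into target
- target in the Wednesday's run at 9.4 h, as a share of the starting material charged

How far does target follow c(starting material)? Saturday's and Tuesday's flasks share c(coupling partner) and c(free catalyst), and Tuesday's holds 1.50 times the starting material. The first readings carry a scatter of 3.25%, and those at 2.2 h carry 1.11%, so this reckoning takes the later pair. Tuesday's 0.1896 M over Saturday's 0.1798 M reads 0.131. That number is the charge response, the logarithm of the target ratio at one time over the logarithm of the charge ratio. The proportional case stands at one, the indifferent case at zero.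

What then carries the rate? Thursday's flask holds half of Saturday's coupling partner and 0.400 of its starting material. At 2.2 h its target is 0.472 of Saturday's. The charge response accounts for a factor 0.887, and the remainder reads as an order in coupling partner of 0.911, steeper than the charge response.

What does Wednesday's flask give? Its starting material is twice Tuesday's. Tuesday's and Wednesday's flasks both hold 0.960 M of coupling partner, and Tuesday's starting material lies closer to Wednesday's than Saturday's does, so Tuesday's flask is the base. If the response read early still holds at 9.4 h, Tuesday's 0.5491 M becomes 0.601 M, which is 25.1% of Wednesday's charge.

The forecast differs from this reckoning. It gives 0.3 (0.17 to 0.45), 0.4 (0.2 to 0.7) and 28.5% (26% to 31%), and it says of its partner order that “this rests on one run changing both charges”. Its Wednesday share stands above the 25.1% reckoned here.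

    free catalyst + starting material → catalyst-substrate complex (71.28 /M/h)
    catalyst-substrate complex + coupling partner → target + free catalyst (9.828 /M/h)
    starting material → decomposed substrate (0.1289 /h)
    free catalyst + impurity → spent catalyst

The flask gives orders of 0.15 and 0.87, and 25.1% for Wednesday's target at 9.4 h. Fitted with the main steps alone, the runs leave a residual of 9.1 times the scatter. Thursday's flask, read through the charge response, gave 0.911 for the coupling partner. Wednesday's target of 0.602 M over Tuesday's 0.5491 M gives a charge response of 0.133 at 9.4 h.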